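At the first reading, 0.64 min into the alpha run, 12.0% of the substrate charged stands as target, while the zeta flask, with more reagent, shows 21.1%. What share of that early speed answers to reagent?

| flask | substrate | reagent | catalyst | target | time |
|---|---|---|---|---|---|
| alpha | 80.0 mM | 240 mM | 1.60 mM |  |  |
| zeta | 80.0 mM | 720 mM | 1.60 mM |  |  |
| beta | 80.0 mM | 240 mM | 1.60 mM | 24.0 mM |  |
| gamma | 160 mM | 240 mM | 1.60 mM |  |  |
| eta | 80.0 mM | 240 mM | 1.60 mM |  | 18 min |

| alpha run: time / min | alpha run: [target] / mM | zeta run: time / min | zeta run: [target] / mM | beta run: time / min | beta run: [target] / mM | gamma run: time / min | gamma run: [target] / mM |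
|---|---|---|---|---|---|---|---|
| 0.64 | 9.6 | 0.64 | 16.9 | 0.64 | 33.2 | 0.64 | 20.7 |
| 1.3 | 17.5 | 1.3 | 24.6 | 1.3 | 36.1 | 1.3 | 34.9 |
| 1.9 | 24.0 | 1.9 | 27.5 | 1.9 | 41.4 | 1.9 | 45.3 |
| 2.6 | 29.5 | 2.6 | 26.2 | 2.6 | 43.6 | 2.6 | 53.3 |
| 3.2 | 34.5 | 3.2 | 23.4 | 3.2 | 45.5 | 3.2 | 60.5 |
| 3.9 | 33.3 | 3.9 | 20.4 | 3.9 | 46.2 | 3.9 | 65.5 |
| 4.5 | 33.3 | 4.5 | 16.5 | 4.5 | 46.1 | 4.5 | 68.3 |

(each reading ± 1 mM)

- Overall: substrate + reagent -> target, with catalyst as catalyst.
- Constant volume, constant temperature.
- A reading of a species includes what of it is bound.
- "The second partner" is reagent.
- An order is taken over about fifteen percent of the charge, up and down.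

* the power of [substrate] that the first rate follows, about the charge of the alpha run; measure it at two percent of substrate made into target (one fixed amount of target, the same in the runs compared)
* the power of [reagent] that the first rate follows, about the charge of the alpha run; measure it at two percent of substrate made into target
* target in the eta run at 18 min, as a share of the substrate charged

I go by hand, in fractions of the substrate charged. In the alpha run the chord from zero to the first reading gives 0.188 min⁻¹, and the chord to the second gives 0.168 min⁻¹. The chords shrink as the curve bends, so I run them back to time zero and get 0.206 min⁻¹. The zeta run gives 0.330 min⁻¹ and 0.237 min⁻¹, hence 0.421 min⁻¹. So the first rate grows 2.04 times for 3.00 times the reagent.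

Now the link that carries the weight. I picture the first rate as a straight line in reagent: one part ignores reagent, the other is proportional to it. Then 0.521 is the reagent share, the fraction of the alpha run's first rate that is proportional to reagent. On such a line the share is also the local power of reagent, so I commit to an order of 0.521, a reading that carries the scatter of 1 mM in each point.

The forecast gives 1 for substrate (0.8 to 1.2), 0.75 for reagent (0.45 to 1.05) and 26% for the eta run (11% to 42%). Its ground for reagent is “Tripling reagent gives only about 2.2 times”. My order is lower than the forecast's.

The simulation gives 0.99, 0.49 and 25.0%; the forecast's reagent order is too high by a factor of 1.53, its other two within tolerance.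

    catalyst + substrate → catalyst-substrate complex (88.20 L mol⁻¹ min⁻¹)
    catalyst-substrate complex + reagent → target + catalyst (330.0 L mol⁻¹ min⁻¹)
    substrate + reagent → target (0.4506 L mol⁻¹ min⁻¹)
    target + reagent → side product (0.7980 L mol⁻¹ min⁻¹)

The weak link was a power stretched over the whole step from alpha to zeta, and reforged it is two branches. The turning of substrate + reagent into target carries the reagent dependence: without it, the order in reagent falls from 0.49 to 0.054. On the catalysed branch at the charge of the alpha run, binding of substrate is the rate-limiting step, slower than the reagent's step. My reagent share of 0.521 leaves 0.479 of the alpha run's first rate as the part that ignores reagent. The order in catalyst is 0.55, and 1.0 with that turning taken away.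

The readings come from a simulation for an exercise; scatter was added.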